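## Analysis of the target

The target 24, 4-{[2,4-dimethoxy-6-(2-oxoheptyl)benzoyl]oxy}-2-methoxy-6-pentylbenzoic acid, is a depside: two separate benzene rings joined by one aryl ester, with no fused ring and no stereocentre, so the task is one of substitution pattern and chemoselectivity only. Ring A is numbered from the carbon bearing the ester carbonyl (C1); it carries methoxy groups on C2 and C4 and the 2-oxoheptyl chain on C6. Ring B is numbered from the carbon bearing the free acid (C1'); it has a methoxy group on C2', the ester oxygen on C4' and a pentyl chain on C6'. The aryl ester is an activated ester and will not tolerate alkoxide, hydroxide, amines or thiolates for long. The ketone makes this worse, because its enol oxygen can reach the ester carbonyl through a six-membered ring and close to an enol lactone, expelling ring B, under base or strong acid. The ester carbonyl is flanked on both sides (C2 methoxy, C6 chain), so a late esterification of a 2,6-disubstituted benzoic acid with the electron-poor ring B phenol would be slow and would have to be run next to that ketone or a mask for it. Ring B needs its two phenolic oxygens told apart and its acid protected by a group that leaves under neutral conditions. The feature the strategy rests on is the ortho relationship on ring A: C1 bears a carbonyl carbon, C6 a CH2, and C2 next to C1 a methoxy group, which is the pattern produced when 3,5-dimethoxybenzyne 17 takes up the CH2–C(=O) bond of a malonate.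

## Retrosynthetic reasoning

**24 to 23.** The last bond cut is the O–CH2Ph bond of a benzyl ester on ring B. Hydrogenolysis is neutral, so the aryl ester and the ketone are not exposed to acid or base in the final step.

**23 to 21 and 22.** The ketone is cut between its carbonyl carbon and the pentyl chain. Cutting on the other side would need a benzylic carbanion ortho to an aryl ester, which would attack that ester. The chosen cut leads back to thioester 21 and the alkylzinc reagent 22. Their palladium-catalysed coupling is non-basic, leaves esters alone, and brings the ketone in only two steps from the end.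

**21 to 20 to 19.** These are functional-group changes at the arylacetic carbon. Thioester 21 comes from acid 20, and 20 from tert-butyl ester 19 by acidolysis, which touches neither the benzyl ester nor the aryl ester. The tert-butyl group is chosen for what it does one step earlier.

**19 to 8 and 16 (through 17).** Two ring A bonds are cut at once: C6–CH2 and C1–C(=O). This removes both ortho substituents in one operation and leaves aryne 17 (from silyl triflate 8) and the mixed malonate 16. In 16 the depside C–O bond already exists, made by acylating a phenol with an unhindered acid. The hindered ester is therefore never made by esterification; it arises by carbon–carbon bond formation within one molecule. The forward reaction has to deliver the malonate carbon to C6 and the aryl ester carbonyl to C1, and the aryl anion must choose the aryl ester over the tert-butyl ester.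

**16 to 14 and 15.** The malonate is cut at its aryl ester C–O bond, giving ring B phenol 14 and the half ester 15. A carbodiimide coupling joins them.

**14 back to 9.** Phenol 14 comes from its methoxymethyl ether 13, which comes from 12 by methylation of the chelated C2' hydroxyl. 12 comes from diol ester 11 by selective protection of the unchelated C4' hydroxyl, 11 from olivetolic acid 10, and 10 from olivetol 9 by ortho-carboxylation. The order is dictated by the hydrogen bond between the C2' hydroxyl and the ester carbonyl: it allows the C4' oxygen to be blocked first, the C2' oxygen methylated second, and the C4' oxygen freed last.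

**8 back to 1.** Silyl triflate 8 comes from ortho-silyl phenol 7, which is released from carbamate 6. 6 comes from carbamate 2 by directed ortho-silylation, and 2 from 3,5-dimethoxyphenol 1. The carbamate places silicon between the phenol oxygen and a methoxy group, which is where the aryne needs it.

## Alternatives that were turned down

**Alternative 1: ring A by cycloaddition onto an alkynoate ester.**
- Disconnection: ring A bonds C1–C2 and C5–C6.
- Forward key step: the but-2-ynoate A2 is the ester of 14 with a butynoic acid whose C4 carries the dioxolane-masked ketone and the pentyl chain. It would be heated in toluene with the 1,3-dioxygenated silyloxy diene A3. The [4+2] adduct aromatizes by eliminating the methoxy group of the ketene acetal carbon and losing silicon, giving salicylate A1.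
- For: the regiochemistry of such dienes with ynoates is dependable, the nucleophilic diene terminus going to the β-carbon. The depside C–O bond is made early on an unhindered acid, so on this point it equals the chosen route.
- Against: A1 has a free C2 hydroxyl, chelated to the ester carbonyl and next to a base-labile aryl ester, which must still be methylated. A β-alkyl ynoate is a sluggish dienophile, and A3 is a hydrolytically and thermally fragile ketene acetal. Aryl ynoates are also conjugate acceptors for any phenoxide set free. The ketone would have to be unmasked with aqueous acid at the end, which is the condition under which enol lactonization onto the aryl ester threatens.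
- Comparison: the acid part of A2 needs several steps of its own, and methylation plus deketalization follow the key step. The chosen route is no shorter after its key step, but it has all three methyl ethers in place beforehand and reveals the ketone under neutral conditions.

**Alternative 2: acylketene capture followed by aldol closure of ring A.**
- Disconnection: the depside C–O bond and ring A bond C1–C6.
- Forward key step: thermolysis of dioxinone A5 in the presence of 14 would release an acylketene, which the phenol traps. An amine base added to the same pot would then promote aldol condensation and dehydration to resorcylate A4.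
- For: this is the most bond-forming single operation of the four routes, since the ester bond and the ring are made in one pot from an acyclic chain. The hindered ester is again formed before it is hindered. After the key step it needs no more steps than the chosen route (methylation, deketalization, hydrogenolysis), so on step economy at and after the key step it is as strong or stronger.
- Against: A4 has two free ring A hydroxyls; the C2 one is chelated and sits beside the aryl ester, so exhaustive methylation under base puts the depside bond at risk. The open-chain triketo aryl ester has a good leaving group, so Claisen-type C-acylation with loss of 14, or pyrone formation, can compete with the aldol. A5 contains three ketone-level carbons and a β-keto ketal, so it is lengthy and delicate to make. The final acidic deketalization has the same weakness as in alternative 1.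
- Comparison: the chosen route gives up the one-pot ring construction. In return its methylation pattern is fixed before the key step, its precursors are made by standard steps, and no phenol has to be alkylated next to the aryl ester.

**Alternative 3: three-component aryloxycarbonylation.**
- Disconnection: the bond from ring A C1 to the carbonyl carbon and the ester C–O bond.
- Forward key step: aryl iodide A7, carbon monoxide A8 and phenol 14 would be joined by a palladium–bisphosphine catalyst with an amine base to give A6.
- For: this is the most convergent plan, with complete halves, all methyl ethers in place, and only deketalization and hydrogenolysis left after A6. Carbonylative esterification of aryl iodides with phenols is a broadly established reaction class. On convergency and on the number of steps after the key step it is stronger than the chosen route.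
- Against: A7 is electron-rich and substituted on both sides of the iodide, so oxidative addition is slow and the acyl–palladium intermediate is shielded. The electron-poor phenoxide of 14 is a weak partner for the ester-forming step, so hydrodehalogenation or non-carbonylative coupling can take over. The aryl ester product must survive amine base at the elevated temperature such couplings need. A7 requires a regioselective iodination and a multistep side-chain synthesis. The ketone is again released by acid next to the aryl ester.
- Comparison: the chosen route makes the same hindered C1–carbonyl bond intramolecularly, by an aryl anion closing on a neighbouring ester, which is much less sensitive to steric shielding than an intermolecular catalytic coupling. It also needs no toxic gas and no ketal.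

Key step: step 10

Remark on the chemistry: the target has no stereogenic element, so no SMILES carries a stereodescriptor; the alkylzinc partner is taken as the commercial bromide 22, which behaves like the iodide in thioester couplings.

## Route

**Step 1**
Reactants: 1 3,5-dimethoxyphenol
Product: 2 3,5-dimethoxyphenyl N-(propan-2-yl)carbamate
Conditions: i-PrNCO, Et3N (cat.), CH2Cl2, rt
Reagents that add atoms: isopropyl isocyanate, CC(C)N=C=O
Why: Base-catalysed addition of a phenol to an isocyanate (carbamoylation); the N–H carbamate is chosen because it can be N-silylated into a strong ortho-directing group and later removed under mild base.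

**Step 2**
Reactants: 2 3,5-dimethoxyphenyl N-(propan-2-yl)carbamate
Product: 6 3,5-dimethoxy-2-(trimethylsilyl)phenyl N-(propan-2-yl)carbamate, via the N-TBS carbamate 3 (not isolated), via the C2-lithiated N-TBS carbamate 4 (not isolated), via the N-TBS C2-trimethylsilyl carbamate 5 (not isolated)
Conditions: TBSOTf, TMEDA, Et2O, 0 °C to rt; n-BuLi, TMEDA, −78 °C; TMSCl, −78 °C to rt; aq NaHSO4 work-up
Reagents that add atoms: chlorotrimethylsilane, C[Si](C)(C)Cl
Why: Directed ortho-metalation: N-silylation to 3 removes the acidic N–H and makes the carbamate a strong director, so n-BuLi/TMEDA should lithiate the position between the carbamate oxygen and a methoxy group (the two such positions are equivalent by symmetry) to give 4, which TMSCl traps as 5. The N–Si bond is hydrolysed on acidic work-up; the only competing site, between the two methoxy groups, lacks the stronger director.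

**Step 3**
Reactants: 6 3,5-dimethoxy-2-(trimethylsilyl)phenyl N-(propan-2-yl)carbamate
Product: 8 3,5-dimethoxy-2-(trimethylsilyl)phenyl trifluoromethanesulfonate, via 3,5-dimethoxy-2-(trimethylsilyl)phenol 7 (not isolated)
Conditions: DBU, Et2NH, MeCN, 40 °C; then PhNTf2, rt
Reagents that add atoms: N-phenylbis(trifluoromethanesulfonimide), O=S(=O)(N(c1ccccc1)S(=O)(=O)C(F)(F)F)C(F)(F)F
Why: DBU-promoted E1cB cleavage of the N–H carbamate, with diethylamine trapping the isocyanate, frees the phenoxide of 7, which is triflated in the same flask by PhNTf2. Not isolating the ortho-silyl phenol avoids protodesilylation of the electron-rich ring.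

**Step 4**
Reactants: 9 olivetol (5-pentylbenzene-1,3-diol)
Product: 10 olivetolic acid (2,4-dihydroxy-6-pentylbenzoic acid)
Conditions: MeOMgOCO2Me (methyl magnesium carbonate, 2 M in DMF), 120 °C; then cold aq HCl
Reagents that add atoms: methyl magnesium carbonate, COC(=O)O[Mg]OC
Why: Kolbe–Schmitt-type ortho-carboxylation of a resorcinol through a magnesium chelate, which delivers CO2 ortho to a phenol oxygen; attack at the carbon between hydroxyl and pentyl (para to the second hydroxyl) gives the salicylic-type acid. The acid is liberated cold to limit decarboxylation.

**Step 5**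
Reactants: 10 olivetolic acid
Product: 11 benzyl 2,4-dihydroxy-6-pentylbenzoate
Conditions: BnBr, KHCO3, DMF, rt to 40 °C
Reagents that add atoms: benzyl bromide, BrCc1ccccc1
Why: SN2 alkylation of the carboxylate; hydrogen carbonate deprotonates the acid but not the phenols, so only the ester should form.

**Step 6**
Reactants: 11 benzyl 2,4-dihydroxy-6-pentylbenzoate
Product: 12 benzyl 2-hydroxy-4-(methoxymethoxy)-6-pentylbenzoate
Conditions: MOMCl, i-Pr2NEt, CH2Cl2, 0 °C
Reagents that add atoms: chloromethyl methyl ether, COCCl
Why: Selective etherification (MOM protection): the C2 hydroxyl is held in a hydrogen bond to the ester carbonyl and is flanked by it, so under a mild amine base at 0 °C only the C4 hydroxyl should react.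

**Step 7**
Reactants: 12 benzyl 2-hydroxy-4-(methoxymethoxy)-6-pentylbenzoate
Product: 13 benzyl 2-methoxy-4-(methoxymethoxy)-6-pentylbenzoate
Conditions: MeI, K2CO3, DMF, 40 °C
Reagents that add atoms: iodomethane, CI
Why: Williamson methylation of the chelated C2 phenol, which needs carbonate in a dipolar solvent and gentle warming; the MOM ether and the benzyl ester are inert to these conditions.

**Step 8**
Reactants: 13 benzyl 2-methoxy-4-(methoxymethoxy)-6-pentylbenzoate
Product: 14 benzyl 4-hydroxy-2-methoxy-6-pentylbenzoate
Conditions: HCl (cat.), MeOH, 40 °C
Reagents that add atoms: none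
Why: Acid-catalysed acetal exchange passes the methoxymethyl group to methanol; the hindered benzyl ester and the methyl ether should not react.

**Step 9**
Reactants: 14 benzyl 4-hydroxy-2-methoxy-6-pentylbenzoate; 15 3-tert-butoxy-3-oxopropanoic acid
Product: 16 benzyl 4-[(3-tert-butoxy-3-oxopropanoyl)oxy]-2-methoxy-6-pentylbenzoate
Conditions: DCC, DMAP (cat.), CH2Cl2, 0 °C to rt
Reagents that add atoms: none
Why: Carbodiimide (Steglich-type) esterification; malonic half esters are activated very readily and the acid is unhindered, so even this electron-poor phenol should be acylated under mild conditions.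

**Step 10**
Reactants: 8 3,5-dimethoxy-2-(trimethylsilyl)phenyl trifluoromethanesulfonate; 16 benzyl 4-[(3-tert-butoxy-3-oxopropanoyl)oxy]-2-methoxy-6-pentylbenzoate
Product: 19 benzyl 4-{[2-(2-tert-butoxy-2-oxoethyl)-4,6-dimethoxybenzoyl]oxy}-2-methoxy-6-pentylbenzoate, via 3,5-dimethoxybenzyne 17 (not isolated), via the cesium benzocyclobutenoxide 18 (not isolated)
Conditions: CsF (3 equiv), MeCN, 80 °C; 8 (1.3 equiv) added slowly
Reagents that add atoms: none
Why: Fluoride removes the silyl group of 8 and triflate departs to give aryne 17, while the basic fluoride medium converts 16 into its stabilized enolate. The enolate carbon should add to ring A C6, the aryne carbon remote from the C2 methoxy group, because the triple bond is distorted so that this carbon is the more electrophilic and the charge that develops at C1 lies next to the inductively withdrawing methoxy-bearing carbon. The aryl anion at C1 then closes onto the aryl ester carbonyl in a 4-exo-trig addition to give 18; this four-membered ring is the only ring formed and it is transient. 18 opens by cleaving the bond between its alkoxide carbon and the former malonate carbon, which restores the ester carbonyl on C1 and leaves a benzylic ester enolate on the C6 CH2 that is protonated on work-up. The closest known reaction type is the fluoride-induced insertion of arynes into the carbon–carbon bond of malonates and β-keto esters (acyl-alkylation). No stereocentre is present in 19, and the two in 18 are erased on ring opening. The step needs site selectivity on 17, secured by the C2 methoxy group, and carbonyl selectivity, secured by the bulk and low electrophilicity of the tert-butyl ester; if aryloxide is expelled from 18 it should re-add to the strained four-membered ketone and lead to the same product. Mono-insertion is favoured by generating 17 slowly against the malonate.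

**Step 11**
Reactants: 19 benzyl 4-{[2-(2-tert-butoxy-2-oxoethyl)-4,6-dimethoxybenzoyl]oxy}-2-methoxy-6-pentylbenzoate
Product: 20 [2-({4-[(benzyloxy)carbonyl]-3-methoxy-5-pentylphenoxy}carbonyl)-3,5-dimethoxyphenyl]acetic acid
Conditions: TFA, CH2Cl2 (1:4), 0 °C to rt
Reagents that add atoms: none
Why: Acidolysis of the tert-butyl ester through the tert-butyl cation (E1); the benzyl ester, the aryl ester and the methyl ethers are stable to TFA at room temperature, and the new acid stays protonated so it does not attack the neighbouring aryl ester.

**Step 12**
Reactants: 20 [2-({4-[(benzyloxy)carbonyl]-3-methoxy-5-pentylphenoxy}carbonyl)-3,5-dimethoxyphenyl]acetic acid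
Product: 21 benzyl 4-({2-[2-(ethylsulfanyl)-2-oxoethyl]-4,6-dimethoxybenzoyl}oxy)-2-methoxy-6-pentylbenzoate
Conditions: EtSH, EDC·HCl, DMAP (cat.), CH2Cl2, 0 °C to rt
Reagents that add atoms: ethanethiol, CCS
Why: Carbodiimide thioesterification (Steglich type) of an unhindered arylacetic acid; the aryl ester is shielded by its two ortho substituents and should resist the thiol at 0 °C with only catalytic DMAP.

**Step 13**
Reactants: 21 benzyl 4-({2-[2-(ethylsulfanyl)-2-oxoethyl]-4,6-dimethoxybenzoyl}oxy)-2-methoxy-6-pentylbenzoate; 22 pentylzinc bromide
Product: 23 benzyl 4-{[2,4-dimethoxy-6-(2-oxoheptyl)benzoyl]oxy}-2-methoxy-6-pentylbenzoate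
Conditions: PdCl2(PPh3)2 (5 mol%), toluene/THF, rt
Reagents that add atoms: none
Why: Fukuyama coupling: the divalent palladium precatalyst is reduced by 22 to zerovalent palladium, which inserts into the C–S bond; transmetalation from zinc and reductive elimination give the ketone. Alkylzinc halides do not add to esters or to the product ketone, and the medium stays non-basic, so the aryl ester, the benzyl ester and the new carbonyl should survive.

**Step 14**
Reactants: 23 benzyl 4-{[2,4-dimethoxy-6-(2-oxoheptyl)benzoyl]oxy}-2-methoxy-6-pentylbenzoate
Product: 24 4-{[2,4-dimethoxy-6-(2-oxoheptyl)benzoyl]oxy}-2-methoxy-6-pentylbenzoic acid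
Conditions: H2 (1 atm), 10% Pd/C, EtOAc, rt
Reagents that add atoms: none
Why: Catalytic hydrogenolysis of the benzyl ester; the aryl ester C–O bond, the aliphatic ketone and the methyl ethers are not reduced at one atmosphere and room temperature, and no acid or base is present to trigger enol lactonization.

## Compound list

1 | 3,5-dimethoxyphenol | COc1cc(O)cc(OC)c1 | starting material
2 | 3,5-dimethoxyphenyl N-(propan-2-yl)carbamate | COc1cc(OC)cc(OC(=O)NC(C)C)c1 | intermediate
3 | 3,5-dimethoxyphenyl N-[tert-butyl(dimethyl)silyl]-N-(propan-2-yl)carbamate | COc1cc(OC)cc(OC(=O)N(C(C)C)[Si](C)(C)C(C)(C)C)c1 | intermediate (not isolated)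
4 | 2-lithio-3,5-dimethoxyphenyl N-[tert-butyl(dimethyl)silyl]-N-(propan-2-yl)carbamate | COc1cc(OC)c([Li])c(OC(=O)N(C(C)C)[Si](C)(C)C(C)(C)C)c1 | intermediate (not isolated)
5 | 3,5-dimethoxy-2-(trimethylsilyl)phenyl N-[tert-butyl(dimethyl)silyl]-N-(propan-2-yl)carbamate | COc1cc(OC)c([Si](C)(C)C)c(OC(=O)N(C(C)C)[Si](C)(C)C(C)(C)C)c1 | intermediate (not isolated)
6 | 3,5-dimethoxy-2-(trimethylsilyl)phenyl N-(propan-2-yl)carbamate | COc1cc(OC)c([Si](C)(C)C)c(OC(=O)NC(C)C)c1 | intermediate
7 | 3,5-dimethoxy-2-(trimethylsilyl)phenol | COc1cc(O)c([Si](C)(C)C)c(OC)c1 | intermediate (not isolated)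
8 | 3,5-dimethoxy-2-(trimethylsilyl)phenyl trifluoromethanesulfonate | COc1cc(OC)c([Si](C)(C)C)c(OS(=O)(=O)C(F)(F)F)c1 | intermediate
9 | olivetol (5-pentylbenzene-1,3-diol) | CCCCCc1cc(O)cc(O)c1 | starting material
10 | olivetolic acid (2,4-dihydroxy-6-pentylbenzoic acid) | CCCCCc1cc(O)cc(O)c1C(=O)O | intermediate
11 | benzyl 2,4-dihydroxy-6-pentylbenzoate | CCCCCc1cc(O)cc(O)c1C(=O)OCc1ccccc1 | intermediate
12 | benzyl 2-hydroxy-4-(methoxymethoxy)-6-pentylbenzoate | CCCCCc1cc(OCOC)cc(O)c1C(=O)OCc1ccccc1 | intermediate
13 | benzyl 2-methoxy-4-(methoxymethoxy)-6-pentylbenzoate | CCCCCc1cc(OCOC)cc(OC)c1C(=O)OCc1ccccc1 | intermediate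
14 | benzyl 4-hydroxy-2-methoxy-6-pentylbenzoate | CCCCCc1cc(O)cc(OC)c1C(=O)OCc1ccccc1 | intermediate
15 | 3-tert-butoxy-3-oxopropanoic acid | CC(C)(C)OC(=O)CC(=O)O | starting material
16 | benzyl 4-[(3-tert-butoxy-3-oxopropanoyl)oxy]-2-methoxy-6-pentylbenzoate | CCCCCc1cc(OC(=O)CC(=O)OC(C)(C)C)cc(OC)c1C(=O)OCc1ccccc1 | intermediate
17 | 3,5-dimethoxybenzyne (1,2-didehydro-3,5-dimethoxybenzene) | COC1=CC(OC)=CC#C1 | intermediate (not isolated)
18 | cesium 7-{4-[(benzyloxy)carbonyl]-3-methoxy-5-pentylphenoxy}-8-(tert-butoxycarbonyl)-3,5-dimethoxybicyclo[4.2.0]octa-1,3,5-trien-7-olate (transient, configuration undefined) | [Cs+].[O-]C1(Oc2cc(CCCCC)c(C(=O)OCc3ccccc3)c(OC)c2)C(C(=O)OC(C)(C)C)c2cc(OC)cc(OC)c21 | intermediate (not isolated)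
19 | benzyl 4-{[2-(2-tert-butoxy-2-oxoethyl)-4,6-dimethoxybenzoyl]oxy}-2-methoxy-6-pentylbenzoate | CCCCCc1cc(OC(=O)c2c(OC)cc(OC)cc2CC(=O)OC(C)(C)C)cc(OC)c1C(=O)OCc1ccccc1 | intermediate
20 | [2-({4-[(benzyloxy)carbonyl]-3-methoxy-5-pentylphenoxy}carbonyl)-3,5-dimethoxyphenyl]acetic acid | CCCCCc1cc(OC(=O)c2c(OC)cc(OC)cc2CC(=O)O)cc(OC)c1C(=O)OCc1ccccc1 | intermediate
21 | benzyl 4-({2-[2-(ethylsulfanyl)-2-oxoethyl]-4,6-dimethoxybenzoyl}oxy)-2-methoxy-6-pentylbenzoate | CCCCCc1cc(OC(=O)c2c(OC)cc(OC)cc2CC(=O)SCC)cc(OC)c1C(=O)OCc1ccccc1 | intermediate
22 | pentylzinc bromide (solution in THF) | CCCCC[Zn]Br | starting material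
23 | benzyl 4-{[2,4-dimethoxy-6-(2-oxoheptyl)benzoyl]oxy}-2-methoxy-6-pentylbenzoate | CCCCCC(=O)Cc1cc(OC)cc(OC)c1C(=O)Oc1cc(CCCCC)c(C(=O)OCc2ccccc2)c(OC)c1 | intermediate
24 | 4-{[2,4-dimethoxy-6-(2-oxoheptyl)benzoyl]oxy}-2-methoxy-6-pentylbenzoic acid | CCCCCC(=O)Cc1cc(OC)cc(OC)c1C(=O)Oc1cc(CCCCC)c(C(=O)O)c(OC)c1 | target

## Step count and least certain steps

Total step count: 14. Longest linear sequence: 11 steps (9 to 24, steps 4 to 14). The three-step branch from 1 to 8 joins at step 10.

**Step 10 (key step).**
- What may go wrong: the malonate may lose its aryloxy group before the aryne is intercepted. This can happen by E1cB fragmentation of the enolate to a ketene or by fluoride attack at the aryl ester, followed by O-arylation of the freed phenoxide. The aryl anion may also close onto the tert-butyl ester, or the product enolate may be arylated a second time.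
- Why: the ring B aryloxide is a good leaving group, and fluoride at 80 °C is both base and nucleophile.
- Fallback, from 8 and 14 back to the route at 19: 8 would be treated under the same fluoride conditions with commercial benzyl tert-butyl malonate, a dialkyl malonate that cannot lose an aryloxide. The aryl anion should close on the less hindered benzyl ester, giving benzyl 2-(2-tert-butoxy-2-oxoethyl)-4,6-dimethoxybenzoate F1. Hydrogenolysis (H2, Pd/C, EtOAc) would give 2-(2-tert-butoxy-2-oxoethyl)-4,6-dimethoxybenzoic acid F2. F2 would then be esterified with 14 (DCC, DMAP, CH2Cl2; Steglich esterification) to give 19. This costs two steps and brings back the hindered esterification, but at a stage where no ketone is present.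

**Step 12.**
- What may go wrong: intramolecular acyl transfer, in which the carboxylate or its activated form closes onto the neighbouring aryl ester carbonyl and expels ring B; ketene formation from the activated arylacetic acid; or slow thiolysis of the aryl ester.
- Why: the acid sits five atoms from an activated ester, and DMAP and the thiol are both present.
- Fallback, from 20 back to the route at 23: 20 would be converted under neutral conditions with 1-chloro-N,N,2-trimethylprop-1-en-1-amine (CH2Cl2, 0 °C) into benzyl 4-{[2-(2-chloro-2-oxoethyl)-4,6-dimethoxybenzoyl]oxy}-2-methoxy-6-pentylbenzoate F3. F3 would be coupled directly with 22 under Pd(PPh3)4 in THF (Negishi acylation) to give 23. No carboxylate, amine base or thiol is present and the thioester stage is skipped.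

**Step 13.**
- What may go wrong: β-hydride elimination from the pentyl–palladium intermediate, leading to reduction of the thioester instead of coupling; or enol lactonization of the new ketone onto the aryl ester, promoted by Lewis-acidic zinc salts.
- Why: the alkyl group carries β-hydrogens, and the product places a ketone enol within reach of an activated ester.
- Fallback, from 21 back to the route at 24: a Liebeskind–Srogl coupling of 21 with (E)-pent-1-en-1-ylboronic acid would be run without base or zinc, using Pd2(dba)3, P(2-furyl)3 and copper thiophene-2-carboxylate Cu(O2CC4H3S) (monovalent copper) in THF at 50 °C. The alkenyl partner has no β-hydride pathway. This would give benzyl 4-({2,4-dimethoxy-6-[(3E)-2-oxohept-3-en-1-yl]benzoyl}oxy)-2-methoxy-6-pentylbenzoate F4. Hydrogenation over Pd/C in EtOAc would then saturate the alkene and cleave the benzyl ester in one operation to give 24.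

**Step 2.**
- What may go wrong: metalation between the two methoxy groups instead of beside the carbamate; migration of the carbamoyl group to carbon if N-silylation is incomplete or the temperature rises; or double silylation.
- Why: every free ring position is activated by two oxygen substituents.
- Fallback, from 1 back to the route at 7: 1 would be brominated ortho to the hydroxyl (NBS, CH2Cl2, −78 °C) to give 2-bromo-3,5-dimethoxyphenol F5, separated from any para isomer. F5 would be O-silylated with hexamethyldisilazane to (2-bromo-3,5-dimethoxyphenoxy)trimethylsilane F6. Treatment with n-BuLi (THF, −78 °C) would give bromine–lithium exchange and a 1,3 shift of silicon from oxygen to carbon, forming 7 as its lithium salt, which is triflated in the same flask as in step 3. The halogen fixes the position of silicon independently of any directing effect.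

**Step 4.**
- What may go wrong: carboxylation at the carbon between the two hydroxyls, incomplete conversion, or decarboxylation of the product during acidic work-up.
- Why: both ortho positions are activated, and the product is a readily decarboxylated β-resorcylic acid.
- Fallback, from 9 back to the route at 13: Vilsmeier–Haack formylation of 9 (POCl3, DMF) would give 2,4-dihydroxy-6-pentylbenzaldehyde F7. Selective protection as in step 6 would give 2-hydroxy-4-(methoxymethoxy)-6-pentylbenzaldehyde F8, and methylation as in step 7 would give 2-methoxy-4-(methoxymethoxy)-6-pentylbenzaldehyde F9. Pinnick oxidation (NaClO2, NaH2PO4, 2-methylbut-2-ene, t-BuOH/H2O) would give 2-methoxy-4-(methoxymethoxy)-6-pentylbenzoic acid F10. Benzylation with BnBr and KHCO3 in DMF would give 13. The acid is formed only after both phenols are capped, so decarboxylation is no longer an issue.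

## Further compounds

F1 | step 10 | benzyl 2-(2-tert-butoxy-2-oxoethyl)-4,6-dimethoxybenzoate | COc1cc(OC)c(C(=O)OCc2ccccc2)c(CC(=O)OC(C)(C)C)c1
F2 | step 10 | 2-(2-tert-butoxy-2-oxoethyl)-4,6-dimethoxybenzoic acid | COc1cc(OC)c(C(=O)O)c(CC(=O)OC(C)(C)C)c1
F3 | step 12 | benzyl 4-{[2-(2-chloro-2-oxoethyl)-4,6-dimethoxybenzoyl]oxy}-2-methoxy-6-pentylbenzoate | CCCCCc1cc(OC(=O)c2c(OC)cc(OC)cc2CC(=O)Cl)cc(OC)c1C(=O)OCc1ccccc1
F4 | step 13 | benzyl 4-({2,4-dimethoxy-6-[(3E)-2-oxohept-3-en-1-yl]benzoyl}oxy)-2-methoxy-6-pentylbenzoate | CCC/C=C/C(=O)Cc1cc(OC)cc(OC)c1C(=O)Oc1cc(CCCCC)c(C(=O)OCc2ccccc2)c(OC)c1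
F5 | step 2 | 2-bromo-3,5-dimethoxyphenol | COc1cc(O)c(Br)c(OC)c1
F6 | step 2 | (2-bromo-3,5-dimethoxyphenoxy)trimethylsilane | COc1cc(O[Si](C)(C)C)c(Br)c(OC)c1
F7 | step 4 | 2,4-dihydroxy-6-pentylbenzaldehyde | CCCCCc1cc(O)cc(O)c1C=O
F8 | step 4 | 2-hydroxy-4-(methoxymethoxy)-6-pentylbenzaldehyde | CCCCCc1cc(OCOC)cc(O)c1C=O
F9 | step 4 | 2-methoxy-4-(methoxymethoxy)-6-pentylbenzaldehyde | CCCCCc1cc(OCOC)cc(OC)c1C=O
F10 | step 4 | 2-methoxy-4-(methoxymethoxy)-6-pentylbenzoic acid | CCCCCc1cc(OCOC)cc(OC)c1C(=O)O
A1 | alternative 1 | 4-[(benzyloxy)carbonyl]-3-methoxy-5-pentylphenyl 2-hydroxy-4-methoxy-6-[(2-pentyl-1,3-dioxolan-2-yl)methyl]benzoate | CCCCCC1(Cc2cc(OC)cc(O)c2C(=O)Oc2cc(CCCCC)c(C(=O)OCc3ccccc3)c(OC)c2)OCCO1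
A2 | alternative 1 | 4-[(benzyloxy)carbonyl]-3-methoxy-5-pentylphenyl 4-(2-pentyl-1,3-dioxolan-2-yl)but-2-ynoate | CCCCCC1(CC#CC(=O)Oc2cc(CCCCC)c(C(=O)OCc3ccccc3)c(OC)c2)OCCO1
A3 | alternative 1 | 1,3-dimethoxy-1-(trimethylsilyloxy)buta-1,3-diene | C=C(OC)C=C(OC)O[Si](C)(C)C
A4 | alternative 2 | 4-[(benzyloxy)carbonyl]-3-methoxy-5-pentylphenyl 2,4-dihydroxy-6-[(2-pentyl-1,3-dioxolan-2-yl)methyl]benzoate | CCCCCC1(Cc2cc(O)cc(O)c2C(=O)Oc2cc(CCCCC)c(C(=O)OCc3ccccc3)c(OC)c2)OCCO1
A5 | alternative 2 | 2,2-dimethyl-6-[2,4-dioxo-5-(2-pentyl-1,3-dioxolan-2-yl)pentyl]-4H-1,3-dioxin-4-one | CCCCCC1(CC(=O)CC(=O)CC2=CC(=O)OC(C)(C)O2)OCCO1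
A6 | alternative 3 | 4-[(benzyloxy)carbonyl]-3-methoxy-5-pentylphenyl 2,4-dimethoxy-6-[(2-pentyl-1,3-dioxolan-2-yl)methyl]benzoate | CCCCCC1(Cc2cc(OC)cc(OC)c2C(=O)Oc2cc(CCCCC)c(C(=O)OCc3ccccc3)c(OC)c2)OCCO1
A7 | alternative 3 | 2-[(2-iodo-3,5-dimethoxyphenyl)methyl]-2-pentyl-1,3-dioxolane | CCCCCC1(Cc2cc(OC)cc(OC)c2I)OCCO1
A8 | alternative 3 | carbon monoxide | [C-]#[O+]
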